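## Analysis of the target

The target (29) is a (3R)-isoflavan. A chroman (rings A and C; O1, C2, C3, C4, C4a–C8a) with a free 7-OH is joined through C3 to a benzene ring B (C1′–C6′), and a 2,2-dimethyl-2H-pyran (ring D) is fused to the C4′–C5′ edge of ring B. Going round ring B: C1′ carries the chroman, C2′ a free hydroxyl, C3′ a prenyl group, C4′ the pyran oxygen, C5′ the pyran CH=, and only C6′ carries hydrogen. C3 is the only stereocentre. It has no partner that could relay configuration, so it must be set absolutely by a catalyst and then kept away from any enolisable or eliminable situation. The chromene alkene, the prenyl alkene (which cyclises onto the C2′ hydroxyl under acid) and two electron-rich phenols rule out acid, hydrogen and oxidants late in the synthesis. The hard part is ring B: the C3′ prenyl lies between two oxygens, where electrophilic prenylation of a resorcinol is unselective, and five of six positions are substituted. The strategy rests on the triad C2′(OH)–C3′(C)–C4′(O) with a carbon substituent on C1′. That pattern is what forms when a vinylketene (carbonyl carbon → C2′, its other three carbons → C5′, C6′, C1′) combines with a siloxyalkyne (→ C3′ and C4′). Ring D can then only close between O4′ and C5′.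

## Retrosynthetic reasoning

29 ⇐ 28. The last bond cut is O7–allyl. The 7-OH must be masked while ring D is built, because a free 7-hydroxychroman is itself a 3-alkoxyphenol that could take up 26. An allyl ether is chosen because Pd(0) removes it under neutral conditions that spare chromene, prenyl and phenols.

28 ⇐ 25 + 26. Ring D is cut at C5′–C4(D) and O4′–C2(D). In the forward direction 26 condenses at C5′ to the quinone methide 27, which closes by oxa-6π electrocyclisation. C5′ is ortho to O4′ and para to O2′, whereas C6′ is meta to both, and O2′ has no free ortho carbon. Only one chromene can therefore form.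

25 ⇐ 24. Only the O4′–Si bond is cut. The silyl group is a consequence of the ring construction and is removed with fluoride.

24 ⇐ 14 + 19. This is the central disconnection. Four ring-B bonds are cut: C5′–C6′, C2′–C3′, C4′–C5′ and C1′–C2′. Forward, the diazo enone 14 becomes vinylketene 20, which adds the siloxyalkyne 19 and passes through 21, 22 and 23 to the phenol. Cutting here places the prenyl group (on the alkyne carbon) between the two oxygens by construction, and leaves the chroman with its stereocentre as a spectator on the enone terminus.

19 ⇐ 16 ⇐ 15. The siloxyalkyne is cut at the alkyne carbon next to the prenyl CH2. Forward, the ester 16 is homologated by one carbon with migration of the prenyl group to the ynolate 18, which is silylated on oxygen.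

14 ⇐ 12 ⇐ 10. The diazo group is removed first, giving the methyl enone 12; forward this is a diazo transfer through the activated diketone 13. Then the C=C bond of 12 is cut to the aldehyde 11, made in the flask from the alcohol 10 and olefinated at once, because 11 is an α-branched β-aryloxy aldehyde.

10 ⇐ 9 ⇐ 8 ⇐ 7. These are oxidation-level and protecting-group changes. The allyl ether cannot be present during the hydrogenation that sets C3, so the 7-oxygen is carried as a benzyl ether up to 7, freed to 8, and allylated together with the carboxyl group to 9.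

7 ⇐ 6. The two hydrogens at C3 and C4 are removed. Forward, a carboxylate-directed asymmetric hydrogenation sets the only stereocentre on a simple acid, early, where the enantiomeric purity can be raised by crystallisation.

6 ⇐ 4 ⇐ 2 + 3, and 2 ⇐ 1. The chromene acid comes from nitrile 4 through amide 5. Nitrile 4 is cut at O1–C2 and C3–C4 into the salicylaldehyde 2 and acrylonitrile 3, and 2 is the 4-O-benzyl ether of 1.

## Alternatives that were turned down

Alternative 1: Ring C is cut at C3–C4 and O1–C2. Forward, the o-quinone methide released from the 2-hydroxybenzyl alcohol A3 adds the ring-B enecarbamate A2 under a chiral phosphoric acid in an inverse-demand oxa-[4+2]. This gives the 2,3-trans aminal A1; reductive excision of the C2 nitrogen and desilylation would then give 29.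
- For: the two halves are joined in the same step that sets C3, catalytically and late. In convergence and in not having to carry a stereocentre through many steps this plan is stronger than the chosen one.
- Against: A2 already contains the whole pentasubstituted ring B with prenyl and chromene, so the real problem is presupposed, not solved. The C2 carbamate can only be removed by ionisation to an oxocarbenium ion and hydride delivery (Lewis acid and silane). Under those conditions the styrenyl chromene alkene and the prenyl alkene are protonated and reduced. The acid catalyst also meets the same alkenes, and the ortho-silyloxy aryl group of A2 crowds the hydrogen-bonded transition state.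
- Comparison: the chosen route accepts a longer linear sequence and gets in return a ring B whose substitution pattern is dictated by mechanism and an endgame free of acid and hydride.

Alternative 2: Only ring D is cut (C5′–C4 and O4′–C2). Forward, the resorcinol A5 condenses with 26 and closes by oxa-6π to the pivalate A4; methanolysis would give 29.
- For: the closure is short, biomimetic and regiochemically forced, and a pivalate is removed as gently as an allyl ether. As a key step it is less risky than a photochemical benzannulation, so on that point it is stronger.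
- Against: it disconnects the easy bonds. A5, with the prenyl between two hydroxyls and the C3 stereocentre, is left to be made. C-prenylation of a 4-substituted resorcinol goes to oxygen or to C5′. Directed metalation between two acetal-protected oxygens would work, but then needs acid deprotection next to the prenyl group. A hydrogenative entry to the isoflavan core cannot coexist with the prenyl group.
- Comparison: the chosen route uses the same closure as its step 14, so nothing is given up. What it adds is a way to the A5-type intermediate 25 in which the alkyne carbon, not an electrophile, places the prenyl group.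

Alternative 3: The chroman is cut at O1–C8a. Forward, the primary alcohol of the p-quinol A7 (from oxidative dearomatisation of a para-alkylphenol) adds 6-exo to the dienone, and acid-induced loss of the tertiary hydroxyl rearomatises ring A to give A6; deallylation would give 29.
- For: the 7-OH appears unprotected and in the right place by mechanism, since the dienone carbonyl becomes the phenol para to C4a. On that point it is stronger than the chosen route, which needs a benzyl-to-allyl exchange.
- Against: the phenol oxidation has to be done in a molecule that holds a more electron-rich chromene-fused ring B and a prenyl group. The rearomatisation needs acid in the presence of the chromene. Neither C3 nor ring B is addressed, and redox steps are spent on an aryl ether bond.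
- Comparison: the chosen strategy puts its risk into the one step that solves ring B and obtains the A-ring ether bond from a simple annulation in step 2.

Key step: step 12

Assumption: the sense of induction of the iridium catalyst in step 4 is assigned by correlation at the first run, and the ligand antipode that gives the (S)-acid 7 is the one used.

## Route

Step 1
Reactants: 1 2,4-dihydroxybenzaldehyde
Product: 2 4-(benzyloxy)-2-hydroxybenzaldehyde
Conditions: BnBr (1.05 equiv), NaHCO3, KI (cat.), MeCN, 80 °C
Reagents that add atoms: benzyl bromide, BrCc1ccccc1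
Why: Williamson etherification; the 2-OH is hydrogen-bonded to the aldehyde and less acidic, so a weak base alkylates only the 4-OH.

Step 2
Reactants: 2 4-(benzyloxy)-2-hydroxybenzaldehyde, 3 acrylonitrile
Product: 4 7-(benzyloxy)-2H-chromene-3-carbonitrile
Conditions: 3 (excess, neat), DABCO (0.5 equiv), 80 °C
Reagents that add atoms: none
Why: Amine-mediated Baylis–Hillman/oxa-Michael annulation of a salicylaldehyde with an acrylic acceptor and loss of water is the standard entry to 3-cyano-2H-chromenes. The benzyl ether keeps the para oxygen from being deprotonated, which would deactivate the aldehyde.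

Step 3
Reactants: 4 7-(benzyloxy)-2H-chromene-3-carbonitrile
Product: 6 7-(benzyloxy)-2H-chromene-3-carboxylic acid, via primary carboxamide 5 (not isolated)
Conditions: NaOH (10% aq.), EtOH, reflux; then HCl to pH 2
Reagents that add atoms: sodium hydroxide, [Na+].[OH-]; water, O
Why: Basic hydrolysis of a conjugated nitrile through the amide; the benzyl ether and the 2H-chromene ring are stable to hot hydroxide.

Step 4
Reactants: 6 7-(benzyloxy)-2H-chromene-3-carboxylic acid
Product: 7 (S)-7-(benzyloxy)chroman-3-carboxylic acid
Conditions: [Ir(cod)(SIPHOX)]BArF (1 mol%), H2 (6 atm), Et3N (0.5 equiv), MeOH, rt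
Reagents that add atoms: none
Why: Carboxylate-directed iridium asymmetric hydrogenation of an α-substituted cinnamic-type acid: the bound carboxylate steers H2 to one face of the trisubstituted C3=C4 bond, so the spiro phosphine–oxazoline ligand sets C3. The descriptor is S because CO2H outranks C2; the spatial arrangement is that of the target. The homogeneous catalyst leaves the benzyl ether intact.

Step 5
Reactants: 7 (S)-7-(benzyloxy)chroman-3-carboxylic acid
Product: 8 (S)-7-hydroxychroman-3-carboxylic acid
Conditions: H2 (1 atm), 10% Pd/C, MeOH, rt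
Reagents that add atoms: none
Why: Hydrogenolysis of the benzyl ether; no other group is reducible and C3 is not touched.

Step 6
Reactants: 8 (S)-7-hydroxychroman-3-carboxylic acid
Product: 9 allyl (S)-7-(allyloxy)chroman-3-carboxylate
Conditions: allyl bromide (2.5 equiv), K2CO3, DMF, rt
Reagents that add atoms: allyl bromide, C=CCBr
Why: Double O-alkylation of carboxylate and phenoxide; carbonate at room temperature does not remove the ester α-proton, so C3 is not epimerised. The allyl ether is put on only now because it would not survive step 4.

Step 7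
Reactants: 9 allyl (S)-7-(allyloxy)chroman-3-carboxylate
Product: 10 [(R)-7-(allyloxy)chroman-3-yl]methanol
Conditions: LiAlH4, THF, 0 °C
Reagents that add atoms: none
Why: Hydride reduction of the ester to the primary alcohol; the aryl allyl ether is inert. The descriptor changes to R only because CH2OH ranks below C2.

Step 8
Reactants: 10 [(R)-7-(allyloxy)chroman-3-yl]methanol
Product: 12 (E)-4-[(R)-7-(allyloxy)chroman-3-yl]but-3-en-2-one, via chroman-3-carbaldehyde 11 (not isolated)
Conditions: Dess–Martin periodinane, NaHCO3, CH2Cl2, 0 °C → rt; then Ph3P=CHC(O)CH3 (2 equiv), rt → 40 °C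
Reagents that add atoms: 1-(triphenylphosphoranylidene)propan-2-one, CC(=O)C=P(c1ccccc1)(c1ccccc1)c1ccccc1
Why: Buffered Dess–Martin oxidation followed in the same flask by Wittig olefination with a stabilised, non-basic ylide, which gives the E enone. The α-branched β-aryloxy aldehyde 11 is never concentrated or chromatographed, which limits enolisation at C3.

Step 9
Reactants: 12 (E)-4-[(R)-7-(allyloxy)chroman-3-yl]but-3-en-2-one
Product: 14 (E)-4-[(R)-7-(allyloxy)chroman-3-yl]-1-diazobut-3-en-2-one, via trifluoroacetyl diketone 13 (not isolated)
Conditions: LiHMDS, THF, −78 °C; CF3CO2CH2CF3; aq. HCl work-up, crude taken on; MsN3, Et3N, H2O, MeCN, rt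
Reagents that add atoms: methanesulfonyl azide, CS(=O)(=O)N=[N+]=[N-]; 2,2,2-trifluoroethyl trifluoroacetate, O=C(OCC(F)(F)F)C(F)(F)F (its acyl group stays only in 13)
Why: Detrifluoroacetylative diazo transfer, the standard route to α′-diazo enones. The amide base removes a methyl proton kinetically at −78 °C, not the γ-proton at C3. Claisen acylation activates that carbon, and the azide transfers N2 with loss of the trifluoroacetyl group as the sulfonamide.

Step 10
Reactants: 15 4-methylpent-3-enoic acid
Product: 16 ethyl 4-methylpent-3-enoate
Conditions: EtI, K2CO3, DMF, rt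
Reagents that add atoms: iodoethane, CCI
Why: Carboxylate O-alkylation under mild base; this avoids acid, which would lactonise the β,γ-unsaturated acid, and strong base, which would move the alkene into conjugation.

Step 11
Reactants: 16 ethyl 4-methylpent-3-enoate
Product: 19 triisopropyl[(5-methylhex-4-en-1-yn-1-yl)oxy]silane, via dibromomethyl ketone enolate 17 (not isolated), via lithium ynolate 18 (not isolated)
Conditions: CH2Br2, LiTMP, THF, −78 °C; then 16; LiHMDS; n-BuLi, −78 °C → rt; TIPSCl, −78 °C → rt
Reagents that add atoms: dibromomethane, BrCBr; chlorotriisopropylsilane, CC(C)[Si](Cl)(C(C)C)C(C)C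
Why: Kowalski ester homologation: LiCHBr2 adds to the ester at −78 °C faster than it enolises the α-CH2, and Br–Li exchange in the dibromo enolate triggers a 1,2-shift of the prenyl group to the ynolate. The bulky chlorosilane then silylates oxygen, giving a siloxyalkyne stable enough to purify.

Step 12
Reactants: 14 (E)-4-[(R)-7-(allyloxy)chroman-3-yl]-1-diazobut-3-en-2-one, 19 triisopropyl[(5-methylhex-4-en-1-yn-1-yl)oxy]silane
Product: 24 6-[(3R)-7-(allyloxy)chroman-3-yl]-2-(3-methylbut-2-en-1-yl)-3-[(triisopropylsilyl)oxy]phenol, via vinylketene 20 (not isolated), via 4-vinylcyclobutenone 21 (not isolated), via dienylketene 22 (not isolated), via cyclohexadienone 23 (not isolated)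
Conditions: 19 (2 equiv), ClCH2CH2Cl (0.3 M, degassed), hν (350 nm lamps, Pyrex), rt until N2 evolution ends; then 80 °C
Reagents that add atoms: none
Why: Irradiation above 300 nm excites only the diazo enone; loss of N2 with 1,2-shift of the alkenyl group (photochemical Wolff rearrangement, forming C5′–C6′) gives vinylketene 20. Ketene 20 adds the electron-rich alkyne 19 in a [2+2] in which the nucleophilic, prenyl-bearing alkyne carbon bonds to the ketene carbonyl carbon (C2′–C3′) and the oxygen-bearing carbon to the ketene α-carbon (C4′–C5′), giving 21. On warming, 21 opens by 4π electrocyclic cleavage of the bond between its carbonyl carbon and its sp3 carbon to dienylketene 22, which closes ring B by thermal disrotatory 6π electrocyclisation between the ketene carbon and the alkene terminus (C1′–C2′) to 23; tautomerisation gives the phenol. This is the diazo-ketone variant of the Danheiser benzannulation with a siloxyalkyne, a known route to resorcinol monosilyl ethers. No stereocentre is created: the sp3 centres of 21 and 23 disappear on ring opening and aromatisation. Regioselectivity is needed only in the [2+2] and comes from matched polarisation (electrophilic ketene carbonyl carbon, nucleophilic alkyne β-carbon); all later events are intramolecular and allow one arene only. C3 keeps its configuration because the medium is neutral and the E alkene holds C3–H away from the ketene carbon, so no 1,5-hydrogen shift can occur. The long wavelength avoids exciting the aryl allyl ether (photo-Claisen), and the excess of 19 competes with ketene dimerisation and with acylation of the product, whose hydroxyl is flanked by two substituents.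

Step 13
Reactants: 24 6-[(3R)-7-(allyloxy)chroman-3-yl]-2-(3-methylbut-2-en-1-yl)-3-[(triisopropylsilyl)oxy]phenol
Product: 25 4-[(3R)-7-(allyloxy)chroman-3-yl]-2-(3-methylbut-2-en-1-yl)benzene-1,3-diol
Conditions: TBAF, AcOH (1:1), THF, 0 °C
Reagents that add atoms: none
Why: Fluoride cleavage of the aryl silyl ether; the acetic acid buffer keeps the electron-rich resorcinol from standing as an oxidisable phenoxide, and allyl ether and prenyl group are untouched.

Step 14
Reactants: 25 4-[(3R)-7-(allyloxy)chroman-3-yl]-2-(3-methylbut-2-en-1-yl)benzene-1,3-diol, 26 3-methylbut-2-enal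
Product: 28 (3R)-7-(allyloxy)-3-[7-hydroxy-2,2-dimethyl-8-(3-methylbut-2-en-1-yl)-2H-chromen-6-yl]chroman, via o-quinone methide 27 (not isolated)
Conditions: 26 (2.5 equiv), ethylenediammonium diacetate (20 mol%), toluene, 110 °C
Reagents that add atoms: none
Why: Ammonium-salt-catalysed formal [3+3] chromene annulation: C-alkylation at C5′, dehydration to the o-quinone methide, then oxa-6π electrocyclisation. C5′ is the only position activated by both hydroxyls and O2′ has no free ortho carbon, so only one 2H-chromene can form. Ring A is an allyl ether, not a phenol, and does not react.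

Step 15
Reactants: 28 (3R)-7-(allyloxy)-3-[7-hydroxy-2,2-dimethyl-8-(3-methylbut-2-en-1-yl)-2H-chromen-6-yl]chroman
Product: 29 (3R)-3-[7-hydroxy-2,2-dimethyl-8-(3-methylbut-2-en-1-yl)-2H-chromen-6-yl]chroman-7-ol
Conditions: Pd(PPh3)4 (5 mol%), morpholine, THF, rt
Reagents that add atoms: none
Why: Tsuji–Trost allyl transfer from the aryl ether to morpholine under neutral conditions. The prenyl group has no leaving group, and the chromene C2–O bond is tertiary and lies nearly in the plane of its cis alkene, so it does not ionise at room temperature.

## Compound list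

1 | 2,4-dihydroxybenzaldehyde | O=Cc1ccc(O)cc1O | starting material
2 | 4-(benzyloxy)-2-hydroxybenzaldehyde | O=Cc1ccc(OCc2ccccc2)cc1O | intermediate
3 | acrylonitrile | C=CC#N | starting material
4 | 7-(benzyloxy)-2H-chromene-3-carbonitrile | N#CC1=Cc2ccc(OCc3ccccc3)cc2OC1 | intermediate
5 | 7-(benzyloxy)-2H-chromene-3-carboxamide | NC(=O)C1=Cc2ccc(OCc3ccccc3)cc2OC1 | intermediate (not isolated)
6 | 7-(benzyloxy)-2H-chromene-3-carboxylic acid | OC(=O)C1=Cc2ccc(OCc3ccccc3)cc2OC1 | intermediate
7 | (S)-7-(benzyloxy)chroman-3-carboxylic acid | OC(=O)[C@@H]1COc2cc(OCc3ccccc3)ccc2C1 | intermediate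
8 | (S)-7-hydroxychroman-3-carboxylic acid | OC(=O)[C@@H]1COc2cc(O)ccc2C1 | intermediate
9 | allyl (S)-7-(allyloxy)chroman-3-carboxylate | C=CCOC(=O)[C@@H]1COc2cc(OCC=C)ccc2C1 | intermediate
10 | [(R)-7-(allyloxy)chroman-3-yl]methanol | OC[C@@H]1COc2cc(OCC=C)ccc2C1 | intermediate
11 | (S)-7-(allyloxy)chroman-3-carbaldehyde | O=C[C@@H]1COc2cc(OCC=C)ccc2C1 | intermediate (not isolated)
12 | (E)-4-[(R)-7-(allyloxy)chroman-3-yl]but-3-en-2-one | CC(=O)/C=C/[C@@H]1COc2cc(OCC=C)ccc2C1 | intermediate
13 | (E)-6-[(R)-7-(allyloxy)chroman-3-yl]-1,1,1-trifluorohex-5-ene-2,4-dione | O=C(CC(=O)/C=C/[C@@H]1COc2cc(OCC=C)ccc2C1)C(F)(F)F | intermediate (not isolated)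
14 | (E)-4-[(R)-7-(allyloxy)chroman-3-yl]-1-diazobut-3-en-2-one | [N-]=[N+]=CC(=O)/C=C/[C@@H]1COc2cc(OCC=C)ccc2C1 | intermediate
15 | 4-methylpent-3-enoic acid | CC(C)=CCC(=O)O | starting material
16 | ethyl 4-methylpent-3-enoate | CCOC(=O)CC=C(C)C | intermediate
17 | 1,1-dibromo-5-methylhex-4-en-2-one (present as its lithium enolate) | CC(C)=CCC(=O)C(Br)Br | intermediate (not isolated)
18 | lithium 5-methylhex-4-en-1-yn-1-olate | CC(C)=CCC#C[O-].[Li+] | intermediate (not isolated)
19 | triisopropyl[(5-methylhex-4-en-1-yn-1-yl)oxy]silane | CC(C)=CCC#CO[Si](C(C)C)(C(C)C)C(C)C | intermediate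
20 | (E)-4-[(R)-7-(allyloxy)chroman-3-yl]buta-1,3-dien-1-one | O=C=C/C=C/[C@@H]1COc2cc(OCC=C)ccc2C1 | intermediate (not isolated)
21 | 4-{(E)-2-[(R)-7-(allyloxy)chroman-3-yl]vinyl}-2-(3-methylbut-2-en-1-yl)-3-[(triisopropylsilyl)oxy]cyclobut-2-en-1-one (both C4 epimers) | CC(C)=CCC1=C(O[Si](C(C)C)(C(C)C)C(C)C)C(/C=C/[C@@H]2COc3cc(OCC=C)ccc3C2)C1=O | intermediate (not isolated)
22 | (3E,5E)-6-[(R)-7-(allyloxy)chroman-3-yl]-2-(3-methylbut-2-en-1-yl)-3-[(triisopropylsilyl)oxy]hexa-1,3,5-trien-1-one | O=C=C(CC=C(C)C)/C(O[Si](C(C)C)(C(C)C)C(C)C)=C\C=C\[C@@H]1COc2cc(OCC=C)ccc2C1 | intermediate (not isolated)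
23 | 6-[(R)-7-(allyloxy)chroman-3-yl]-2-(3-methylbut-2-en-1-yl)-3-[(triisopropylsilyl)oxy]cyclohexa-2,4-dien-1-one (both C6 epimers) | CC(C)=CCC1=C(O[Si](C(C)C)(C(C)C)C(C)C)C=CC([C@@H]2COc3cc(OCC=C)ccc3C2)C1=O | intermediate (not isolated)
24 | 6-[(3R)-7-(allyloxy)chroman-3-yl]-2-(3-methylbut-2-en-1-yl)-3-[(triisopropylsilyl)oxy]phenol | CC(C)=CCc1c(O)c([C@@H]2COc3cc(OCC=C)ccc3C2)ccc1O[Si](C(C)C)(C(C)C)C(C)C | intermediate
25 | 4-[(3R)-7-(allyloxy)chroman-3-yl]-2-(3-methylbut-2-en-1-yl)benzene-1,3-diol | CC(C)=CCc1c(O)c([C@@H]2COc3cc(OCC=C)ccc3C2)ccc1O | intermediate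
26 | 3-methylbut-2-enal | CC(C)=CC=O | starting material
27 | 4-[(3R)-7-(allyloxy)chroman-3-yl]-3-hydroxy-6-[(Z)-3-methylbut-2-en-1-ylidene]-2-(3-methylbut-2-en-1-yl)cyclohexa-2,4-dien-1-one | CC(C)=CCC1=C(O)C([C@@H]2COc3cc(OCC=C)ccc3C2)=C/C(=C/C=C(C)C)C1=O | intermediate (not isolated)
28 | (3R)-7-(allyloxy)-3-[7-hydroxy-2,2-dimethyl-8-(3-methylbut-2-en-1-yl)-2H-chromen-6-yl]chroman | CC(C)=CCc1c(O)c([C@@H]2COc3cc(OCC=C)ccc3C2)cc2c1OC(C)(C)C=C2 | intermediate
29 | (3R)-3-[7-hydroxy-2,2-dimethyl-8-(3-methylbut-2-en-1-yl)-2H-chromen-6-yl]chroman-7-ol | CC(C)=CCc1c(O)c([C@@H]2COc3cc(O)ccc3C2)cc2c1OC(C)(C)C=C2 | target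

## Step count and least certain steps

Total step count: 15. Longest linear sequence: 13 (steps 1–9 and 12–15); the siloxyalkyne branch (steps 10–11) joins at step 12.

Step 12 (key step). The photogenerated vinylketene 20 carries no stabilising substituent. It may dimerise, be trapped by the phenol already formed, or isomerise E→Z under the light and then lose C3–H by a 1,5-hydrogen shift, all before the bimolecular [2+2] with the hindered alkyne 19 takes place. The fallback separates ketene formation from ring formation and replaces the [2+2]/4π sequence by an anionic addition. It sets out from 14 and returns at 24. C-silylation of 14 (TIPSOTf, i-Pr2NEt, Et2O, 0 °C) would give (E)-4-[(R)-7-(allyloxy)chroman-3-yl]-1-diazo-1-(triisopropylsilyl)but-3-en-2-one F1. Photochemical Wolff rearrangement of F1 would give the (triisopropylsilyl)vinylketene (E)-4-[(R)-7-(allyloxy)chroman-3-yl]-2-(triisopropylsilyl)buta-1,3-dien-1-one F2, a ketene that does not dimerise and can be purified. In the dark, lithium ynolate 18 (made as in step 11 and used before silylation) would add through its prenyl-bearing carbon to the ketene carbonyl of F2. 6π closure, tautomerisation and a 1,3 carbon-to-oxygen silyl shift should then place the silyl group on O4′ and give 24 on protonation.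

Step 4. The enantioselectivity on this 7-alkoxy cyclic acid may fall short, because the ether oxygen O1 next to C2 offers the metal a second binding site. The fallback replaces catalysis by resolution. It sets out from 6 and returns at 8. Hydrogenation of 6 over Pd/C would reduce C3=C4 and cleave the benzyl ether in one operation to racemic 7-hydroxychroman-3-carboxylic acid F3. Crystallisation with one antipode of 1-phenylethylamine would give the salt of the (S)-acid, 1-phenylethylammonium (S)-7-hydroxychroman-3-carboxylate F4 (the antipode that makes the S-acid salt the less soluble one is used). Acidification liberates 8.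

Step 8. Configuration at C3 may erode by enolisation of aldehyde 11, or by β-elimination and re-addition of the aryloxide, if the olefination of this α-branched aldehyde is slow. The fallback reverses polarity so that no aldehyde is ever placed on C3. It sets out from 10 and returns at 12. A Mitsunobu reaction of 10 with 1-phenyl-1H-tetrazole-5-thiol would give 5-({[(S)-7-(allyloxy)chroman-3-yl]methyl}sulfanyl)-1-phenyl-1H-tetrazole F5. Molybdate/H2O2 oxidation would give the sulfone 5-({[(S)-7-(allyloxy)chroman-3-yl]methyl}sulfonyl)-1-phenyl-1H-tetrazole F6. Julia–Kocienski olefination (KHMDS, DME, −60 °C) with 2-methyl-1,3-dioxolane-2-carbaldehyde would give 2-{(E)-2-[(R)-7-(allyloxy)chroman-3-yl]vinyl}-2-methyl-1,3-dioxolane F7. Mild acid hydrolysis of the ketal (PPTS, aqueous acetone) would give 12. The sulfonyl carbanion sits on the exocyclic carbon, so C3 is neither deprotonated nor able to expel the aryloxide.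

Step 14. The hindered, easily oxidised 2-prenylresorcinol 25 may condense slowly. Prolonged heating then invites cyclisation of the prenyl group onto a neighbouring hydroxyl and self-condensation of 26. The fallback builds ring D by a sigmatropic route. It sets out from 25 and returns at 28. Copper-catalysed O-alkylation of the less hindered O4′–H (2-methylbut-3-yn-2-yl trifluoroacetate, DBU, CuCl2 cat., MeCN, 0 °C) would give the propargyl ether 6-[(3R)-7-(allyloxy)chroman-3-yl]-3-[(2-methylbut-3-yn-2-yl)oxy]-2-(3-methylbut-2-en-1-yl)phenol F8. Heating F8 in xylene at about 130 °C should bring about propargyl Claisen rearrangement to C5′ (C3′ is blocked), 1,5-hydrogen shift and oxa-6π closure to 28. This is below the temperature at which the A-ring allyl ether rearranges.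

## Further compounds

F1 | step 12 | (E)-4-[(R)-7-(allyloxy)chroman-3-yl]-1-diazo-1-(triisopropylsilyl)but-3-en-2-one | CC(C)[Si](C(C)C)(C(C)C)C(=[N+]=[N-])C(=O)/C=C/[C@@H]1COc2cc(OCC=C)ccc2C1
F2 | step 12 | (E)-4-[(R)-7-(allyloxy)chroman-3-yl]-2-(triisopropylsilyl)buta-1,3-dien-1-one | CC(C)[Si](C(C)C)(C(C)C)C(=C=O)/C=C/[C@@H]1COc2cc(OCC=C)ccc2C1
F3 | step 4 | rac-7-hydroxychroman-3-carboxylic acid | OC(=O)C1COc2cc(O)ccc2C1
F4 | step 4 | 1-phenylethylammonium (S)-7-hydroxychroman-3-carboxylate (one amine enantiomer, its stereocentre left unspecified in the SMILES) | [O-]C(=O)[C@@H]1COc2cc(O)ccc2C1.CC([NH3+])c1ccccc1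
F5 | step 8 | 5-({[(S)-7-(allyloxy)chroman-3-yl]methyl}sulfanyl)-1-phenyl-1H-tetrazole | c1ccccc1-n1nnnc1SC[C@@H]1COc2cc(OCC=C)ccc2C1
F6 | step 8 | 5-({[(S)-7-(allyloxy)chroman-3-yl]methyl}sulfonyl)-1-phenyl-1H-tetrazole | c1ccccc1-n1nnnc1S(=O)(=O)C[C@@H]1COc2cc(OCC=C)ccc2C1
F7 | step 8 | 2-{(E)-2-[(R)-7-(allyloxy)chroman-3-yl]vinyl}-2-methyl-1,3-dioxolane | CC1(/C=C/[C@@H]2COc3cc(OCC=C)ccc3C2)OCCO1
F8 | step 14 | 6-[(3R)-7-(allyloxy)chroman-3-yl]-3-[(2-methylbut-3-yn-2-yl)oxy]-2-(3-methylbut-2-en-1-yl)phenol | CC(C)=CCc1c(O)c([C@@H]2COc3cc(OCC=C)ccc3C2)ccc1OC(C)(C)C#C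
A1 | alternative 1 | methyl N-[(2S,3R)-7-(tert-butyldimethylsilyloxy)-3-{7-(tert-butyldimethylsilyloxy)-2,2-dimethyl-8-(3-methylbut-2-en-1-yl)-2H-chromen-6-yl}chroman-2-yl]carbamate (2,3-trans) | CC(C)=CCc1c(O[Si](C)(C)C(C)(C)C)c([C@@H]2[C@@H](NC(=O)OC)Oc3cc(O[Si](C)(C)C(C)(C)C)ccc3C2)cc2c1OC(C)(C)C=C2
A2 | alternative 1 | methyl N-{(E)-2-[7-(tert-butyldimethylsilyloxy)-2,2-dimethyl-8-(3-methylbut-2-en-1-yl)-2H-chromen-6-yl]vinyl}carbamate | COC(=O)N/C=C/c1cc2C=CC(C)(C)Oc2c(CC=C(C)C)c1O[Si](C)(C)C(C)(C)C
A3 | alternative 1 | 5-(tert-butyldimethylsilyloxy)-2-(hydroxymethyl)phenol | OCc1ccc(O[Si](C)(C)C(C)(C)C)cc1O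
A4 | alternative 2 | (3R)-3-[7-hydroxy-2,2-dimethyl-8-(3-methylbut-2-en-1-yl)-2H-chromen-6-yl]chroman-7-yl pivalate | CC(C)=CCc1c(O)c([C@@H]2COc3cc(OC(=O)C(C)(C)C)ccc3C2)cc2c1OC(C)(C)C=C2
A5 | alternative 2 | (3R)-3-[2,4-dihydroxy-3-(3-methylbut-2-en-1-yl)phenyl]chroman-7-yl pivalate | CC(C)=CCc1c(O)c([C@@H]2COc3cc(OC(=O)C(C)(C)C)ccc3C2)ccc1O
A6 | alternative 3 | (3R)-3-[7-(allyloxy)-2,2-dimethyl-8-(3-methylbut-2-en-1-yl)-2H-chromen-6-yl]chroman-7-ol | C=CCOc1c([C@@H]2COc3cc(O)ccc3C2)cc2C=CC(C)(C)Oc2c1CC=C(C)C
A7 | alternative 3 | 4-{(2R)-2-[7-(allyloxy)-2,2-dimethyl-8-(3-methylbut-2-en-1-yl)-2H-chromen-6-yl]-3-hydroxypropyl}-4-hydroxycyclohexa-2,5-dien-1-one | C=CCOc1c([C@@H](CC2(O)C=CC(=O)C=C2)CO)cc2C=CC(C)(C)Oc2c1CC=C(C)C
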